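**Retrosynthetic overview**

1. Pterocarpan numbering is used (ring A: C1–C4, C4a, C11b; ring B: O5, C6, C6a, C11a, C11b, C4a; ring C: C6a, C6b, C10a, O11, C11a; ring D: C6b–C10a). Lespecyrtin E4 (22) ⇐ deallylation of 21 ⇐ transannular C–H insertion: a chiral dirhodium carbene at C6a, made from hydrazone 19 of the nine-membered ketone 18, inserts into a C11a–H bond.
2. Enabling feature: C11a is a benzylic CH2 bound to O11 and to the electron-rich ring A, and it lies 1,5 to C6a through ring D (C6a–C6b–C10a–O11–C11a). The bond C6a–C11a is shared by rings B and C, and the other five bonds of ring B (C6a–C6–O5–C4a–C11b–C11a) are already present in the nine-membered ring, so one stitch closes ring C and, as the last ring of the skeleton, ring B, and sets both stereocentres.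
3. 18 ⇐ phenoxide/α-bromoketone ring closure (O5–C6) of 16 ⇐ α-bromination of 14 ⇐ Mitsunobu ether (O11–C11a) between acetophenone 8 (ring D with pyran and prenyl) and benzylic alcohol 13 (ring A with pyran).
4. 8 ⇐ 1-(2,4,5-trihydroxyphenyl)ethanone 1 by two O-alkylations and one thermal step (aromatic Claisen brings the C10 prenyl, propargyl Claisen/oxa-6π closes the ring D pyran); 13 ⇐ 2,2-dimethyl-2H-chromen-7-ol 9 by ortho-formylation, silylation and reduction.
5. Order of ring formation: ring A pyran (bought in 9), ring D pyran (step 4), temporary nine-membered ring (step 11), then rings C and B by the same bond in step 13; no ring is formed afterwards.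

Key step: step 13

Remark: 1 and 9 are treated as catalogue compounds (9 is otherwise two steps from 7-hydroxy-2,2-dimethylchroman-4-one by NaBH4 reduction and acid dehydration), and the enantiomer of Rh2(PTAD)4 used is the one that gives the configuration drawn.

**Route**

Step 1
Reactants: 1 1-(2,4,5-trihydroxyphenyl)ethanone; 2 3-chloro-3-methylbut-1-yne
Product: 3 1-[2,5-dihydroxy-4-(2-methylbut-3-yn-2-yloxy)phenyl]ethanone
Conditions: K2CO3, KI, CuI (cat.), acetone, 55 °C
Reagents that add atoms: 3-chloro-3-methylbut-1-yne (compound 2), C#CC(C)(C)Cl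
Why: Copper-assisted O-propargylation (SN1-type substitution of the tertiary propargylic chloride by a phenoxide) should go to the 4-OH, which is para to the acetyl group and so the most acidic, while the 2-OH is held in a hydrogen bond to the carbonyl and the 5-OH is a less acidic meta phenol.

Step 2
Reactants: 3 1-[2,5-dihydroxy-4-(2-methylbut-3-yn-2-yloxy)phenyl]ethanone
Product: 4 1-[2,5-dihydroxy-4-(2-methylbut-3-en-2-yloxy)phenyl]ethanone
Conditions: H2 (1 atm), Pd/CaCO3 poisoned with Pb(OAc)2 (Lindlar catalyst), quinoline, EtOAc, rt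
Reagents that add atoms: none
Why: Lindlar semihydrogenation takes the terminal alkyne to the alkene and should stop there, leaving ketone and phenols untouched, so that the ether becomes a 1,1-dimethylallyl ether fit for an aromatic Claisen rearrangement.

Step 3
Reactants: 4 1-[2,5-dihydroxy-4-(2-methylbut-3-en-2-yloxy)phenyl]ethanone; 2 3-chloro-3-methylbut-1-yne
Product: 5 1-[2-hydroxy-4-(2-methylbut-3-en-2-yloxy)-5-(2-methylbut-3-yn-2-yloxy)phenyl]ethanone
Conditions: K2CO3, KI, CuI (cat.), acetone, 55 °C
Reagents that add atoms: 3-chloro-3-methylbut-1-yne (compound 2), C#CC(C)(C)Cl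
Why: The same phenoxide propargylation now meets only one free, non-chelated phenol (5-OH), the 2-OH staying hydrogen-bonded to the acetyl group.

Step 4
Reactants: 5 1-[2-hydroxy-4-(2-methylbut-3-en-2-yloxy)-5-(2-methylbut-3-yn-2-yloxy)phenyl]ethanone
Product: 7 1-[6,8-dihydroxy-2,2-dimethyl-7-(3-methylbut-2-en-1-yl)-2H-chromen-5-yl]ethanone, via C-prenylated propargyl ether 6 (not isolated)
Conditions: N,N-diethylaniline, 185 °C, argon
Reagents that add atoms: none
Why: Two thermal sigmatropic sequences should run in one pot: the aromatic Claisen rearrangement of the 1,1-dimethylallyl ether delivers a prenyl group to C3, its only free ortho position, and the propargyl ether then undergoes Claisen rearrangement to its only free ortho carbon (C6), 1,5-hydrogen shift and oxa-6π electrocyclisation to the 2,2-dimethyl-2H-pyran of ring D.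

Step 5
Reactants: 7 1-[6,8-dihydroxy-2,2-dimethyl-7-(3-methylbut-2-en-1-yl)-2H-chromen-5-yl]ethanone
Product: 8 1-[6-hydroxy-2,2-dimethyl-7-(3-methylbut-2-en-1-yl)-8-(prop-2-en-1-yloxy)-2H-chromen-5-yl]ethanone
Conditions: allyl bromide, K2CO3, acetone, 40 °C
Reagents that add atoms: allyl bromide, C=CCBr
Why: Williamson allylation should take the free 8-OH because the 6-OH is hydrogen-bonded to the acetyl group; the allyl ether is the only protecting group carried to the end.

Step 6
Reactants: 9 2,2-dimethyl-2H-chromen-7-ol; 10 paraformaldehyde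
Product: 11 7-hydroxy-2,2-dimethyl-2H-chromene-6-carbaldehyde
Conditions: MgCl2, Et3N, (CH2O)n, MeCN, 80 °C; cold dilute aq. HCl work-up
Reagents that add atoms: paraformaldehyde (compound 10), C=O
Why: Magnesium-phenoxide-directed ortho-formylation (hydroxymethylation, then hydride transfer to a second formaldehyde) is specific for the position ortho to the phenol and should choose C6, para to the ring oxygen and unhindered, over C8 between the two oxygens, while the basic medium spares the chromene.

Step 7
Reactants: 11 7-hydroxy-2,2-dimethyl-2H-chromene-6-carbaldehyde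
Product: 12 7-[(tert-butyldimethylsilyl)oxy]-2,2-dimethyl-2H-chromene-6-carbaldehyde
Conditions: TBSCl, imidazole, DMF, rt
Reagents that add atoms: tert-butyldimethylsilyl chloride, CC(C)(C)[Si](C)(C)Cl
Why: Imidazole-mediated O-silylation masks the ring A oxygen (later O5) until the ring closure of step 11.

Step 8
Reactants: 12 7-[(tert-butyldimethylsilyl)oxy]-2,2-dimethyl-2H-chromene-6-carbaldehyde
Product: 13 {7-[(tert-butyldimethylsilyl)oxy]-2,2-dimethyl-2H-chromen-6-yl}methanol
Conditions: NaBH4, MeOH, 0 °C
Reagents that add atoms: none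
Why: Borohydride reduction of the aldehyde gives the primary benzylic alcohol, and short contact at 0 °C should limit silyl migration from the phenol oxygen to the alkoxide.

Step 9
Reactants: 8 1-[6-hydroxy-2,2-dimethyl-7-(3-methylbut-2-en-1-yl)-8-(prop-2-en-1-yloxy)-2H-chromen-5-yl]ethanone; 13 {7-[(tert-butyldimethylsilyl)oxy]-2,2-dimethyl-2H-chromen-6-yl}methanol
Product: 14 1-[6-({7-[(tert-butyldimethylsilyl)oxy]-2,2-dimethyl-2H-chromen-6-yl}methoxy)-2,2-dimethyl-7-(3-methylbut-2-en-1-yl)-8-(prop-2-en-1-yloxy)-2H-chromen-5-yl]ethanone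
Conditions: PPh3, DIAD, THF, 0 °C to rt
Reagents that add atoms: none
Why: Mitsunobu etherification joins the two halves, since the chelated phenol of 8 is acidic enough to protonate the betaine and then displaces the oxyphosphonium of the primary, electron-rich benzylic alcohol, forming the O11–C11a ether.

Step 10
Reactants: 14 1-[6-({7-[(tert-butyldimethylsilyl)oxy]-2,2-dimethyl-2H-chromen-6-yl}methoxy)-2,2-dimethyl-7-(3-methylbut-2-en-1-yl)-8-(prop-2-en-1-yloxy)-2H-chromen-5-yl]ethanone
Product: 16 2-bromo-1-[6-({7-[(tert-butyldimethylsilyl)oxy]-2,2-dimethyl-2H-chromen-6-yl}methoxy)-2,2-dimethyl-7-(3-methylbut-2-en-1-yl)-8-(prop-2-en-1-yloxy)-2H-chromen-5-yl]ethanone, via trimethylsilyl enol ether 15 (not isolated)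
Conditions: LiN(SiMe3)2, TMSCl, THF, −78 °C; then NBS, THF, −78 °C
Reagents that add atoms: chlorotrimethylsilane, C[Si](C)(C)Cl; N-bromosuccinimide, BrN1C(=O)CCC1=O
Why: Kinetic enolisation of the only enolisable position (the methyl ketone) and silyl trapping let NBS brominate the silyl enol ether, the most nucleophilic alkene present, at −78 °C before the chromene, prenyl or allyl double bonds react (α-bromination of a ketone through its silyl enol ether).

Step 11
Reactants: 16 2-bromo-1-[6-({7-[(tert-butyldimethylsilyl)oxy]-2,2-dimethyl-2H-chromen-6-yl}methoxy)-2,2-dimethyl-7-(3-methylbut-2-en-1-yl)-8-(prop-2-en-1-yloxy)-2H-chromen-5-yl]ethanone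
Product: 18 nine-membered keto diether (ring D carbon C6b–C6a(=O)–C6H2–O5–ring A carbon C4a; ring A carbon C11b–C11aH2–O11–ring D carbon C10a; both dimethylpyrans, O-allyl at C9 and prenyl at C10 in place), via caesium phenoxide 17 (not isolated)
Conditions: CsF, DMF, 40 °C, syringe-pump addition of 16 (final 2 mM)
Reagents that add atoms: none
Why: Fluoride cleaves the aryl silyl ether and the caesium phenoxide should close the nine-membered ring by an intramolecular Williamson SN2 reaction at the very reactive α-keto bromide, with high dilution and the five sp2 carbons and two ortho-phenylene units of the forming ring favouring closure over oligomerisation.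

Step 12
Reactants: 18 nine-membered keto diether
Product: 19 hydrazone of 18 (C6a=N–NH2)
Conditions: N2H4·H2O (excess), AcOH (cat.), EtOH, 70 °C, degassed
Reagents that add atoms: hydrazine hydrate, NN
Why: Acid-catalysed condensation of the ketone with excess hydrazine should give the free hydrazone (excess suppresses azine formation, degassing suppresses diimide), the precursor of the diazo compound.

Step 13
Reactants: 19 hydrazone of 18
Product: 21 (6aR,11aR)-9-O-allyl-lespecyrtin E4, via diazo compound 20 (not isolated)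
Conditions: MnO2, MeCN, 0 °C; filtration; Rh2(PTAD)4 (1 mol%, enantiomer chosen for (6aR,11aR)-21), MeCN/CH2Cl2, −20 °C to rt
Reagents that add atoms: none
Why: Proposed new method: MnO2 dehydrogenates the hydrazone to diazo compound 20, from which the chiral dirhodium carboxylate forms a donor/donor rhodium carbene at C6a that inserts, through a concerted three-centre hydride-transfer/C–C-forming transition state, into a C11a–H bond lying 1,5 to it (C6a–C6b–C10a–O11–C11a). The closest known reaction type is the enantioselective intramolecular C–H insertion of donor/donor rhodium carbenes, made in the same way from 2-(benzyloxy)aryl ketone hydrazones, which gives cis-2,3-disubstituted 2,3-dihydrobenzofurans; new here are the transannular setting in a nine-membered ring and the aryloxymethyl substituent on the carbene. The one new bond C6a–C11a closes ring C as a 1,5-insertion (five-membered transition state through O11) and in the same event closes ring B transannularly, the six atoms C6a, C6, O5, C4a, C11b and C11a of the nine-membered ring becoming the last ring of the skeleton. C11a (which enantiotopic benzylic hydrogen is replaced) and C6a (which carbene face receives that hydrogen) are both set by the chiral carboxylate ligands, and their cis relation is fixed because the hydrogen moves to C6a on the face where C11a bonds and because a six/five ring fusion formed across the medium ring cannot be trans. The step needs C–H insertion to win over 1,2-hydride shift from C6, over attack on ring A at C4 and over cyclopropanation of the chromene, prenyl and allyl double bonds. The substrate should secure this because the C11a–H bonds are the most hydridic in the molecule (benzylic, alpha to O11, on a ring with ortho and para oxygen), the medium ring holds them near C6a while turning C6 toward C11b and away from C4, the ortho chromene double bond and the prenyl CH2 of ring D cannot be reached without a four-membered or meta-bridged ring, and a donor/donor carbene with bulky carboxylates is slow in bimolecular alkene additions.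

Step 14
Reactants: 21 (6aR,11aR)-9-O-allyl-lespecyrtin E4
Product: 22 lespecyrtin E4, (6aR,11aR)
Conditions: Pd(PPh3)4 (cat.), morpholine, THF, rt
Reagents that add atoms: none
Why: Zerovalent palladium ionises the allyl aryl ether to a π-allyl complex that morpholine intercepts (Tsuji–Trost deallylation), which should free the C9 phenol under neutral conditions that leave the acid-labile benzylic C11a–O11 bond, both chromenes and the prenyl group untouched, with no stereocentre involved.

**Compound list**

1 | 1-(2,4,5-trihydroxyphenyl)ethanone | CC(=O)c1cc(O)c(O)cc1O | starting material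
2 | 3-chloro-3-methylbut-1-yne | C#CC(C)(C)Cl | starting material
3 | 1-[2,5-dihydroxy-4-(2-methylbut-3-yn-2-yloxy)phenyl]ethanone | CC(=O)c1cc(O)c(OC(C)(C)C#C)cc1O | intermediate
4 | 1-[2,5-dihydroxy-4-(2-methylbut-3-en-2-yloxy)phenyl]ethanone | CC(=O)c1cc(O)c(OC(C)(C)C=C)cc1O | intermediate
5 | 1-[2-hydroxy-4-(2-methylbut-3-en-2-yloxy)-5-(2-methylbut-3-yn-2-yloxy)phenyl]ethanone | CC(=O)c1cc(OC(C)(C)C#C)c(OC(C)(C)C=C)cc1O | intermediate
6 | 1-[2,4-dihydroxy-3-(3-methylbut-2-en-1-yl)-5-(2-methylbut-3-yn-2-yloxy)phenyl]ethanone (Claisen product, not isolated) | CC(=O)c1cc(OC(C)(C)C#C)c(O)c(CC=C(C)C)c1O | intermediate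
7 | 1-[6,8-dihydroxy-2,2-dimethyl-7-(3-methylbut-2-en-1-yl)-2H-chromen-5-yl]ethanone | CC(=O)c1c(O)c(CC=C(C)C)c(O)c2OC(C)(C)C=Cc12 | intermediate
8 | 1-[6-hydroxy-2,2-dimethyl-7-(3-methylbut-2-en-1-yl)-8-(prop-2-en-1-yloxy)-2H-chromen-5-yl]ethanone | CC(=O)c1c(O)c(CC=C(C)C)c(OCC=C)c2OC(C)(C)C=Cc12 | intermediate
9 | 2,2-dimethyl-2H-chromen-7-ol | CC1(C)C=Cc2ccc(O)cc2O1 | starting material
10 | paraformaldehyde (formaldehyde unit) | C=O | starting material
11 | 7-hydroxy-2,2-dimethyl-2H-chromene-6-carbaldehyde | CC1(C)C=Cc2cc(C=O)c(O)cc2O1 | intermediate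
12 | 7-[(tert-butyldimethylsilyl)oxy]-2,2-dimethyl-2H-chromene-6-carbaldehyde | CC1(C)C=Cc2cc(C=O)c(O[Si](C)(C)C(C)(C)C)cc2O1 | intermediate
13 | {7-[(tert-butyldimethylsilyl)oxy]-2,2-dimethyl-2H-chromen-6-yl}methanol | CC1(C)C=Cc2cc(CO)c(O[Si](C)(C)C(C)(C)C)cc2O1 | intermediate
14 | 1-[6-({7-[(tert-butyldimethylsilyl)oxy]-2,2-dimethyl-2H-chromen-6-yl}methoxy)-2,2-dimethyl-7-(3-methylbut-2-en-1-yl)-8-(prop-2-en-1-yloxy)-2H-chromen-5-yl]ethanone | CC(=O)c1c(OCc3cc4C=CC(C)(C)Oc4cc3O[Si](C)(C)C(C)(C)C)c(CC=C(C)C)c(OCC=C)c2OC(C)(C)C=Cc12 | intermediate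
15 | trimethylsilyl enol ether of 14 (not isolated) | C=C(O[Si](C)(C)C)c1c(OCc3cc4C=CC(C)(C)Oc4cc3O[Si](C)(C)C(C)(C)C)c(CC=C(C)C)c(OCC=C)c2OC(C)(C)C=Cc12 | intermediate
16 | 2-bromo-1-[6-({7-[(tert-butyldimethylsilyl)oxy]-2,2-dimethyl-2H-chromen-6-yl}methoxy)-2,2-dimethyl-7-(3-methylbut-2-en-1-yl)-8-(prop-2-en-1-yloxy)-2H-chromen-5-yl]ethanone | O=C(CBr)c1c(OCc3cc4C=CC(C)(C)Oc4cc3O[Si](C)(C)C(C)(C)C)c(CC=C(C)C)c(OCC=C)c2OC(C)(C)C=Cc12 | intermediate
17 | desilylated bromoketone, 2-bromo-1-{6-[(7-hydroxy-2,2-dimethyl-2H-chromen-6-yl)methoxy]-2,2-dimethyl-7-(3-methylbut-2-en-1-yl)-8-(prop-2-en-1-yloxy)-2H-chromen-5-yl}ethanone, present as its caesium phenoxide (not isolated) | O=C(CBr)c1c(OCc3cc4C=CC(C)(C)Oc4cc3O)c(CC=C(C)C)c(OCC=C)c2OC(C)(C)C=Cc12 | intermediate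
18 | nine-membered keto diether (ring atoms C6a(=O), C6, O5, C4a, C11b, C11a, O11, C10a, C6b; ring A and ring D each with their fused 2,2-dimethyl-2H-pyran; O-allyl at C9; prenyl at C10) | O=C1COc2cc3OC(C)(C)C=Cc3cc2COc2c(CC=C(C)C)c(OCC=C)c3OC(C)(C)C=Cc3c12 | intermediate
19 | hydrazone of 18 | NN=C1COc2cc3OC(C)(C)C=Cc3cc2COc2c(CC=C(C)C)c(OCC=C)c3OC(C)(C)C=Cc3c12 | intermediate
20 | diazo compound from 19 (not isolated) | [N-]=[N+]=C1COc2cc3OC(C)(C)C=Cc3cc2COc2c(CC=C(C)C)c(OCC=C)c3OC(C)(C)C=Cc3c12 | intermediate
21 | (6aR,11aR)-9-O-allyl-lespecyrtin E4 (cis-fused pterocarpan, all six rings in place) | CC(C)=CCc1c(OCC=C)c2c(c3c1O[C@H]1c4cc5c(cc4OC[C@@H]31)OC(C)(C)C=C5)C=CC(C)(C)O2 | intermediate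
22 | lespecyrtin E4, (6aR,11aR) | CC(C)=CCc1c(O)c2c(c3c1O[C@H]1c4cc5c(cc4OC[C@@H]31)OC(C)(C)C=C5)C=CC(C)(C)O2 | target

**Step count and risks**

Total step count: 14. Longest linear sequence: 11 steps (steps 1–5 and 9–14); steps 6–8 form the ring A branch.

Steps most likely to fail:

1. Step 13 (Proposed new method). What may go wrong: 1,2-hydride migration from C6 to the carbene carbon, or carbene dimerisation, may outrun the transannular insertion, and discrimination between the two enantiotopic C11a hydrogens may be eroded by the conformational demands of the medium ring. The fallback uses known chemistry, an acceptor-stabilised carbene without β-hydrogens and no medium ring; it sets out from 14 and comes back to the route at 21. Ketone 14 is converted by detrifluoroacetylative diazo transfer (LiN(SiMe3)2, CF3CO2CH2CF3; then MsN3, Et3N) into the α-diazoketone F1, whose silver-catalysed Wolff rearrangement in methanol (PhCO2Ag, Et3N) gives the methyl arylacetate F2. Diazo transfer (4-acetamidobenzenesulfonyl azide, DBU, MeCN) gives the aryldiazoacetate F3, which undergoes the well-precedented enantioselective 1,5 C–H insertion into the benzylic ether C–H bond with Rh2(S-PTTL)4 in toluene at low temperature to give the cis-2-aryl-2,3-dihydrobenzofuran-3-carboxylate F4. LiAlH4 reduces the ester to the primary alcohol F5, TBAF frees the ring A phenol to give the hydroxy phenol F6, and an intramolecular Mitsunobu etherification (PPh3, DIAD, THF) closes ring B, again as the last ring, to give 21.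

2. Step 11. What may go wrong: intermolecular alkylation (oligomer formation) may compete with the slow nine-membered ring closure, and fluoride may substitute the bromide. The fallback closes the same ether from the alcohol side by redox condensation on neutral species; it sets out from 16 and comes back at 18. Bromide 16 is displaced with CsOAc in DMF to give the α-acetoxy ketone F7; K2CO3 in methanol removes the acetate and the aryl silyl group to give the α-hydroxy ketone phenol F8; intramolecular Mitsunobu etherification (PPh3, DIAD, THF, 2 mM, slow addition) then forms the O5–C6 bond and gives 18.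

3. Step 12. What may go wrong: condensation at the di-ortho-substituted, ring-constrained ketone may be slow, and hot basic hydrazine may expel the α-aryloxy group (ring-opening elimination) or reduce alkenes through adventitious diimide. The fallback reaches the diazo compound by sulfinate loss instead of hydrazone oxidation; it sets out from 18 and comes back at diazo compound 20, which goes on to 21 as in step 13. Ketone 18 is condensed with 4-methylbenzenesulfonohydrazide (MeOH, pyridinium 4-toluenesulfonate cat.) to the N-tosylhydrazone F9, which on deprotonation with NaH and warming in the presence of Rh2(PTAD)4 of the hand appropriate for 21 loses sulfinate (Bamford–Stevens) to give 20 in situ.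

**Further compounds**

F1 | step 13 | α-diazoketone from 14, 2-diazo-1-[6-({7-[(tert-butyldimethylsilyl)oxy]-2,2-dimethyl-2H-chromen-6-yl}methoxy)-2,2-dimethyl-7-(3-methylbut-2-en-1-yl)-8-(prop-2-en-1-yloxy)-2H-chromen-5-yl]ethanone | [N-]=[N+]=CC(=O)c1c(OCc3cc4C=CC(C)(C)Oc4cc3O[Si](C)(C)C(C)(C)C)c(CC=C(C)C)c(OCC=C)c2OC(C)(C)C=Cc12
F2 | step 13 | methyl arylacetate, methyl 2-[6-({7-[(tert-butyldimethylsilyl)oxy]-2,2-dimethyl-2H-chromen-6-yl}methoxy)-2,2-dimethyl-7-(3-methylbut-2-en-1-yl)-8-(prop-2-en-1-yloxy)-2H-chromen-5-yl]acetate | COC(=O)Cc1c(OCc3cc4C=CC(C)(C)Oc4cc3O[Si](C)(C)C(C)(C)C)c(CC=C(C)C)c(OCC=C)c2OC(C)(C)C=Cc12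
F3 | step 13 | aryldiazoacetate, methyl 2-diazo-2-[same aryl as in F2]acetate | COC(=O)C(=[N+]=[N-])c1c(OCc3cc4C=CC(C)(C)Oc4cc3O[Si](C)(C)C(C)(C)C)c(CC=C(C)C)c(OCC=C)c2OC(C)(C)C=Cc12
F4 | step 13 | methyl cis-(2R,3S)-2-{7-[(tert-butyldimethylsilyl)oxy]-2,2-dimethyl-2H-chromen-6-yl}-2,3-dihydrobenzofuran-3-carboxylate on ring D (pyran, O-allyl and prenyl in place) | COC(=O)[C@H]1c2c3C=CC(C)(C)Oc3c(OCC=C)c(CC=C(C)C)c2O[C@H]1c1cc2C=CC(C)(C)Oc2cc1O[Si](C)(C)C(C)(C)C
F5 | step 13 | cis-(2R,3R)-3-(hydroxymethyl)-2-(silyloxychromenyl)-2,3-dihydrobenzofuran from F4 | OC[C@H]1c2c3C=CC(C)(C)Oc3c(OCC=C)c(CC=C(C)C)c2O[C@H]1c1cc2C=CC(C)(C)Oc2cc1O[Si](C)(C)C(C)(C)C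
F6 | step 13 | cis-(2R,3R)-3-(hydroxymethyl)-2-(7-hydroxy-2,2-dimethyl-2H-chromen-6-yl)-2,3-dihydrobenzofuran from F5 | OC[C@H]1c2c3C=CC(C)(C)Oc3c(OCC=C)c(CC=C(C)C)c2O[C@H]1c1cc2C=CC(C)(C)Oc2cc1O
F7 | step 11 | α-acetoxy ketone from 16 | CC(=O)OCC(=O)c1c(OCc3cc4C=CC(C)(C)Oc4cc3O[Si](C)(C)C(C)(C)C)c(CC=C(C)C)c(OCC=C)c2OC(C)(C)C=Cc12
F8 | step 11 | α-hydroxy ketone phenol, 2-hydroxy-1-{6-[(7-hydroxy-2,2-dimethyl-2H-chromen-6-yl)methoxy]-2,2-dimethyl-7-(3-methylbut-2-en-1-yl)-8-(prop-2-en-1-yloxy)-2H-chromen-5-yl}ethanone | OCC(=O)c1c(OCc3cc4C=CC(C)(C)Oc4cc3O)c(CC=C(C)C)c(OCC=C)c2OC(C)(C)C=Cc12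
F9 | step 12 | N-tosylhydrazone of 18 | Cc1ccc(cc1)S(=O)(=O)NN=C1COc2cc3OC(C)(C)C=Cc3cc2COc2c(CC=C(C)C)c(OCC=C)c3OC(C)(C)C=Cc3c12
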